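**Retrosynthetic overview**

- The strategy rests on the 1,2,3,5-tetrasubstituted benzene ring C3a–C4–C5–C6–C7–C7a, fused to the dihydrofuran through O1–C7a and C3–C3a. O1–C2–C3 is therefore the three-atom tether of a 1,6-diyne (ynol ether C7a≡C7, silylalkyne C3a≡C4), and C5–C6 is an alkoxyalkyne.
- Key disconnection: a rhodium-catalysed (2+2+2) cycloaddition of the ynol-ether diyne with benzyloxyethyne forms C3a–C7a, C4–C5 and C6–C7 and closes the benzene and dihydrofuran rings in one event. The diyne comes from an anti-selective allenylindium addition (C2–C3 bond, both stereocentres) followed by ynol-ether formation with trichloroethylene.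
- C4 is meta to both ring oxygens, so electrophilic ipso-halogenation of a C4 silane would lose to C–H halogenation at C5, C7 and the resorcinol ring. The silyl group is therefore benzyldimethylsilyl, which is oxidised to the C4 phenol and converted to the triflate.
- The oxolane is built last. A trans-4,5-diaryl lactone from the mirror-image propargylic series is α-arylated by the C4 triflate (C4–C3′), C3′ is inverted by kinetic protonation, and aryl addition then Et3SiH/BF3 reduction sets C2′.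
- All eight phenols travel as benzyl ethers and are released by hydrogenolysis, because the oxolane would not survive Lewis-acid ether cleavage. Ring order: benzene with dihydrofuran (step 7), lactone (step 13), oxolane (step 17).

Key step: step 7

Assumption: (S)-BINOL with Ti(OiPr)4 is taken to deliver the alkynylzinc to the Si face of the aryl aldehyde, as it does with benzaldehyde, giving the (R)-carbinol (and (R)-BINOL the (S)-carbinol); each batch is to be checked by Mosher ester analysis before use.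

**Route**

Step 1
Reactants: 1 ethynylmagnesium bromide; 2 benzyl(chloro)dimethylsilane
Product: 3 benzyl(ethynyl)dimethylsilane
Conditions: THF, 0 °C to rt
Reagents that add atoms: none
Why: Nucleophilic substitution at silicon by an alkynyl Grignard reagent is routine and gives an alkyne whose silyl group can later be oxidised (benzyl is removable from silicon by fluoride).

Step 2
Reactants: 3 benzyl(ethynyl)dimethylsilane; 4 3,5-bis(benzyloxy)benzaldehyde
Product: 6 (R)-propargylic alcohol, via ethylzinc silylacetylide 5 (not isolated)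
Conditions: 3, Et2Zn, toluene, reflux; then (S)-BINOL (40 mol%), Ti(OiPr)4 (1 equiv), 4, CH2Cl2, rt; aq. NH4Cl
Reagents that add atoms: none
Why: BINOL–titanium-catalysed enantioselective alkynylzinc addition is well established for aromatic aldehydes, and the (S)-ligand should direct Si-face attack so that the carbinol centre is set as R.

Step 3
Reactants: 6 (R)-propargylic alcohol
Product: 7 (R)-propargylic mesylate
Conditions: MsCl, Et3N, CH2Cl2, −78 °C; used crude at once
Reagents that add atoms: methanesulfonyl chloride, CS(=O)(=O)Cl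
Why: O-sulfonylation proceeds with retention at carbon, and the meta-alkoxy groups do not assist ionisation, so the benzylic propargylic mesylate should survive if kept cold and used directly.

Step 4
Reactants: 7 (R)-propargylic mesylate; 8 4-(benzyloxy)benzaldehyde
Product: 10 (1S,2S)-homopropargylic alcohol, via allenylindium 9 (not isolated)
Conditions: Pd(OAc)2 (5 mol%), PPh3 (5 mol%), InI (1.5 equiv), THF–HMPA (3:1), rt
Reagents that add atoms: none
Why: In this palladium-catalysed, indium-mediated umpolung propargylation, zerovalent palladium opens the mesylate by anti SN2′ substitution, transmetalation gives allenylindium 9, and SE2′ addition to the aldehyde through a cyclic transition state forms the C2–C3 bond with net inversion at the former mesylate carbon (C3, S) and the anti relationship that fixes C2 as S.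

Step 5
Reactants: 10 (1S,2S)-homopropargylic alcohol; 11 trichloroethylene
Product: 14 ynol-ether diyne, via dichlorovinyl ether 12 (not isolated), via lithium alkynyl ether 13 (not isolated)
Conditions: KH, THF, 0 °C; 11, −50 °C to rt; then n-BuLi (2.2 equiv), −78 °C; MeOH, −78 °C
Reagents that add atoms: none
Why: In the trichloroethylene route to ynol ethers the potassium alkoxide adds to dichloroacetylene formed in situ, and n-butyllithium then effects elimination and chlorine–lithium exchange to the lithium alkynyl ether, which methanol protonates; the carbinol C–O bond is never broken, so both stereocentres are retained.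

Step 6
Reactants: 15 benzyl alcohol; 11 trichloroethylene
Product: 18 benzyloxyethyne, via benzyl dichlorovinyl ether 16 (not isolated), via lithium benzyloxyacetylide 17 (not isolated)
Conditions: KH, THF, 0 °C; 11, −50 °C to rt; then n-BuLi (2.2 equiv), −78 °C; MeOH, −78 °C; kept cold in solution
Reagents that add atoms: none
Why: The same alkoxide addition, elimination and chlorine–lithium exchange sequence converts a primary alcohol into its terminal ynol ether, which is stable below room temperature and is used promptly.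

Step 7
Reactants: 14 ynol-ether diyne; 18 benzyloxyethyne
Product: 19 4-silyl-6-benzyloxy-2,3-dihydrobenzofuran
Conditions: [Rh(cod)2]BF4 (10 mol%), rac-BINAP (10 mol%), H2 activation then argon, CH2Cl2, rt; slow addition of 14 to 18 (3 equiv)
Reagents that add atoms: none
Why: Proposed new method: the cationic monovalent rhodium–BINAP fragment should bind the ynol-ether and silylalkyne units of 14 and couple them oxidatively to a rhodacyclopentadiene in which the C3a–C7a bond and the O1–C2–C3–C3a–C7a dihydrofuran ring already exist, after which 18 inserts into the Rh–C7 bond and reductive elimination forms C6–C7 and C4–C5 and releases the arene. The closest known reaction type is the rhodium/BINAP (2+2+2) cycloaddition of ynamide-tethered 1,6-diynes with monoalkynes to indolines; the oxygen analogue with an ynol-ether tether and an alkoxyalkyne partner has not been shown. The five-membered ring closes by intramolecular alkyne–alkyne oxidative cyclisation on rhodium (C3a–C7a), and the benzene ring closes by insertion of the third alkyne and reductive elimination. No stereocentre is created: C2 and C3 lie in the tether, carry no bond that is labile under these neutral conditions and pass through unchanged. The step needs regioselectivity (benzyloxy-bearing carbon to C7, CH to C4) and cross- over homo-cyclotrimerisation; the bulky benzyldimethylsilyl group on C4 should steer the substituted alkyne carbon to the unhindered C7 end, slow addition of the diyne into excess 18 limits diyne self-coupling, and room temperature avoids retro-ene loss of ketene from the secondary ynol ether.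

Step 8
Reactants: 19 4-silyl-6-benzyloxy-2,3-dihydrobenzofuran
Product: 21 dihydrobenzofuran-4-ol, via aryldimethylsilanol 20 (not isolated)
Conditions: TBAF, THF, 0 °C to rt; then KHCO3, 30% H2O2, MeOH, 40 °C
Reagents that add atoms: hydrogen peroxide, OO; water, O
Why: Fluoride expels the benzyl group from silicon (the best carbanion leaving group present), and the resulting aryl silanol undergoes Tamao–Fleming oxidation with retention at C4 under basic, non-electrophilic conditions that leave the electron-rich rings untouched.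

Step 9
Reactants: 21 dihydrobenzofuran-4-ol
Product: 22 C4 aryl triflate
Conditions: PhNTf2, Et3N, DMAP (10 mol%), CH2Cl2, rt
Reagents that add atoms: N-phenylbis(trifluoromethanesulfonimide), O=S(=O)(N(c1ccccc1)S(=O)(=O)C(F)(F)F)C(F)(F)F
Why: O-sulfonylation of the phenol with a mild triflyl donor gives the cross-coupling handle without exposing the C2–O1 benzylic ether to acid.

Step 10
Reactants: 23 ethynyl(trimethyl)silane; 4 3,5-bis(benzyloxy)benzaldehyde
Product: 25 (S)-propargylic alcohol, via ethylzinc trimethylsilylacetylide 24 (not isolated)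
Conditions: 23, Et2Zn, toluene, reflux; then (R)-BINOL (40 mol%), Ti(OiPr)4 (1 equiv), 4, CH2Cl2, rt; aq. NH4Cl
Reagents that add atoms: none
Why: The same BINOL–titanium-catalysed alkynylzinc addition with the antipodal ligand should give Re-face attack and the (S)-carbinol needed for the oxolane half.

Step 11
Reactants: 25 (S)-propargylic alcohol
Product: 26 (S)-propargylic mesylate
Conditions: MsCl, Et3N, CH2Cl2, −78 °C; used crude at once
Reagents that add atoms: methanesulfonyl chloride, CS(=O)(=O)Cl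
Why: O-sulfonylation with retention, as in step 3.

Step 12
Reactants: 26 (S)-propargylic mesylate; 8 4-(benzyloxy)benzaldehyde
Product: 28 (1R,2R)-homopropargylic alcohol, via allenylindium 27 (not isolated)
Conditions: Pd(OAc)2 (5 mol%), PPh3 (5 mol%), InI (1.5 equiv), THF–HMPA (3:1), rt
Reagents that add atoms: none
Why: The palladium-catalysed, indium-mediated propargylation of step 4 in the mirror-image series (anti SN2′, then SE2′ through a cyclic transition state) sets the future C4′ and C5′ centres with the anti relationship.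

Step 13
Reactants: 28 (1R,2R)-homopropargylic alcohol
Product: 31 trans-4,5-diaryl lactone, via alkenylborane 29 (not isolated), via hydroxy acid 30 (not isolated)
Conditions: Cy2BH (2.5 equiv), THF, 0 °C to rt; NaOH, 30% H2O2, 0 to 50 °C; then HCl to pH 2, rt
Reagents that add atoms: hydrogen peroxide, OO; water, O
Why: Silylalkyne hydroboration–oxidation places boron on the silicon-bearing carbon and alkaline peroxide converts the α-silyl alkenylborane into the carboxylic acid, which lactonises with the γ-hydroxyl on acidification; neither stereocentre is involved, so the 4,5-trans lactone results.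

Step 14
Reactants: 31 trans-4,5-diaryl lactone; 22 C4 aryl triflate
Product: 33 3,4-trans α-aryl lactone, via zinc enolate 32 (not isolated)
Conditions: 31, LiHMDS, THF, −78 °C; ZnCl2, −78 °C to rt; then 22, Pd2(dba)3 (2.5 mol%), XPhos (10 mol%), THF, 60 °C
Reagents that add atoms: none
Why: Palladium-catalysed α-arylation of a zinc enolate (Negishi/Reformatsky-type) tolerates the lactone and the triflate, and the C4–C3′ bond forms anti to the C4′ aryl group, giving the 3,4-trans lactone, which is also the thermodynamic epimer.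

Step 15
Reactants: 33 3,4-trans α-aryl lactone
Product: 35 3,4-cis α-aryl lactone, via lithium enolate 34 (not isolated)
Conditions: LDA (1.3 equiv), THF, −78 °C; 2,6-di-tert-butyl-4-methylphenol (3 equiv), −78 °C; aq. NH4Cl, −78 °C
Reagents that add atoms: none
Why: Kinetic protonation of the planar lithium enolate by a bulky phenol should occur on the face opposite the adjacent C4′ aryl group, placing the C3′ hydrogen trans and the benzofuranyl group cis to it (C3′ R); the less stable cis lactone is kept away from base thereafter.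

Step 16
Reactants: 35 3,4-cis α-aryl lactone; 36 1-(benzyloxy)-4-bromobenzene
Product: 39 cyclic hemiketal, via aryllithium 37 (not isolated), via arylcerium dichloride 38 (not isolated)
Conditions: 36, n-BuLi, THF, −78 °C; anhydrous CeCl3, THF, −78 °C; then 35, −78 °C; pH 7 buffer, −78 °C; used crude at once
Reagents that add atoms: none
Why: Organocerium carbonyl addition uses a weakly basic aryl nucleophile that adds once to the lactone at low temperature without removing the acidic C3′ proton; the tetrahedral adduct persists until quench and is taken on as the hemiketal before the open hydroxy ketone can epimerise.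

Step 17
Reactants: 39 cyclic hemiketal
Product: 40 octabenzyl ether of the target
Conditions: Et3SiH (5 equiv), BF3·OEt2 (3 equiv), CH2Cl2, −78 to −40 °C
Reagents that add atoms: none
Why: Reductive deoxygenation of a cyclic hemiketal proceeds by Lewis-acid ionisation to the 2-aryl oxocarbenium ion and hydride delivery anti to the C3′ substituent, which sets C2′ as R with the 2′,3′-cis relationship; low temperature and excess silane favour capture over loss of the C3′ proton.

Step 18
Reactants: 40 octabenzyl ether of the target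
Product: 41 CNP0202577.4
Conditions: H2 (1 atm), 10% Pd/C, EtOAc–MeOH (1:1), rt
Reagents that add atoms: none
Why: Hydrogenolysis of the eight primary aryl benzyl ethers over palladium on carbon is neutral and faster than cleavage of the hindered ring benzylic C–O bonds, so no stereocentre of the oxolane is exposed to acid.

**Compound list**

1 | ethynylmagnesium bromide | C#C[Mg]Br | starting material
2 | benzyl(chloro)dimethylsilane | C[Si](C)(Cl)Cc1ccccc1 | starting material
3 | benzyl(ethynyl)dimethylsilane | C#C[Si](C)(C)Cc1ccccc1 | intermediate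
4 | 3,5-bis(benzyloxy)benzaldehyde | O=Cc1cc(OCc2ccccc2)cc(OCc2ccccc2)c1 | starting material
5 | {[benzyl(dimethyl)silyl]ethynyl}(ethyl)zinc | CC[Zn]C#C[Si](C)(C)Cc1ccccc1 | intermediate (not isolated)
6 | (1R)-1-[3,5-bis(benzyloxy)phenyl]-3-[benzyl(dimethyl)silyl]prop-2-yn-1-ol | O[C@@H](C#C[Si](C)(C)Cc1ccccc1)c1cc(OCc2ccccc2)cc(OCc2ccccc2)c1 | intermediate
7 | (1R)-1-[3,5-bis(benzyloxy)phenyl]-3-[benzyl(dimethyl)silyl]prop-2-yn-1-yl methanesulfonate | CS(=O)(=O)O[C@@H](C#C[Si](C)(C)Cc1ccccc1)c1cc(OCc2ccccc2)cc(OCc2ccccc2)c1 | intermediate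
8 | 4-(benzyloxy)benzaldehyde | O=Cc1ccc(OCc2ccccc2)cc1 | starting material
9 | (aS)-{1-[benzyl(dimethyl)silyl]-3-[3,5-bis(benzyloxy)phenyl]propa-1,2-dien-1-yl}(iodo)indium methanesulfonate | CS(=O)(=O)O[In](I)C([Si](C)(C)Cc1ccccc1)=[C@@]=C([H])c1cc(OCc2ccccc2)cc(OCc2ccccc2)c1 | intermediate (not isolated)
10 | (1S,2S)-1-[4-(benzyloxy)phenyl]-2-[3,5-bis(benzyloxy)phenyl]-4-[benzyl(dimethyl)silyl]but-3-yn-1-ol | O[C@H](c1ccc(OCc2ccccc2)cc1)[C@H](C#C[Si](C)(C)Cc1ccccc1)c1cc(OCc2ccccc2)cc(OCc2ccccc2)c1 | intermediate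
11 | trichloroethylene | ClC=C(Cl)Cl | starting material
12 | benzyl{(3S,4S)-4-[4-(benzyloxy)phenyl]-3-[3,5-bis(benzyloxy)phenyl]-4-{[(E)-1,2-dichloroethenyl]oxy}but-1-yn-1-yl}dimethylsilane | Cl/C=C(/Cl)O[C@H](c1ccc(OCc2ccccc2)cc1)[C@H](C#C[Si](C)(C)Cc1ccccc1)c1cc(OCc2ccccc2)cc(OCc2ccccc2)c1 | intermediate (not isolated)
13 | lithium 2-{[(1S,2S)-1-[4-(benzyloxy)phenyl]-2-[3,5-bis(benzyloxy)phenyl]-4-[benzyl(dimethyl)silyl]but-3-yn-1-yl]oxy}ethynide | [Li]C#CO[C@H](c1ccc(OCc2ccccc2)cc1)[C@H](C#C[Si](C)(C)Cc1ccccc1)c1cc(OCc2ccccc2)cc(OCc2ccccc2)c1 | intermediate (not isolated)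
14 | benzyl{(3S,4S)-4-[4-(benzyloxy)phenyl]-3-[3,5-bis(benzyloxy)phenyl]-4-(ethynyloxy)but-1-yn-1-yl}dimethylsilane | C#CO[C@H](c1ccc(OCc2ccccc2)cc1)[C@H](C#C[Si](C)(C)Cc1ccccc1)c1cc(OCc2ccccc2)cc(OCc2ccccc2)c1 | intermediate
15 | benzyl alcohol | OCc1ccccc1 | starting material
16 | benzyl (E)-1,2-dichloroethenyl ether | Cl/C=C(/Cl)OCc1ccccc1 | intermediate (not isolated)
17 | [(benzyloxy)ethynyl]lithium | [Li]C#COCc1ccccc1 | intermediate (not isolated)
18 | (benzyloxy)ethyne | C#COCc1ccccc1 | intermediate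
19 | benzyl{(2S,3S)-6-(benzyloxy)-2-[4-(benzyloxy)phenyl]-3-[3,5-bis(benzyloxy)phenyl]-2,3-dihydro-1-benzofuran-4-yl}dimethylsilane | C(Oc1ccc([C@H]2Oc3cc(OCc4ccccc4)cc([Si](C)(C)Cc4ccccc4)c3[C@@H]2c2cc(OCc3ccccc3)cc(OCc3ccccc3)c2)cc1)c1ccccc1 | intermediate
20 | {(2S,3S)-6-(benzyloxy)-2-[4-(benzyloxy)phenyl]-3-[3,5-bis(benzyloxy)phenyl]-2,3-dihydro-1-benzofuran-4-yl}dimethylsilanol | C(Oc1ccc([C@H]2Oc3cc(OCc4ccccc4)cc([Si](C)(C)O)c3[C@@H]2c2cc(OCc3ccccc3)cc(OCc3ccccc3)c2)cc1)c1ccccc1 | intermediate (not isolated)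
21 | (2S,3S)-6-(benzyloxy)-2-[4-(benzyloxy)phenyl]-3-[3,5-bis(benzyloxy)phenyl]-2,3-dihydro-1-benzofuran-4-ol | C(Oc1ccc([C@H]2Oc3cc(OCc4ccccc4)cc(O)c3[C@@H]2c2cc(OCc3ccccc3)cc(OCc3ccccc3)c2)cc1)c1ccccc1 | intermediate
22 | (2S,3S)-6-(benzyloxy)-2-[4-(benzyloxy)phenyl]-3-[3,5-bis(benzyloxy)phenyl]-2,3-dihydro-1-benzofuran-4-yl trifluoromethanesulfonate | C(Oc1ccc([C@H]2Oc3cc(OCc4ccccc4)cc(OS(=O)(=O)C(F)(F)F)c3[C@@H]2c2cc(OCc3ccccc3)cc(OCc3ccccc3)c2)cc1)c1ccccc1 | intermediate
23 | ethynyl(trimethyl)silane | C#C[Si](C)(C)C | starting material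
24 | ethyl[(trimethylsilyl)ethynyl]zinc | CC[Zn]C#C[Si](C)(C)C | intermediate (not isolated)
25 | (1S)-1-[3,5-bis(benzyloxy)phenyl]-3-(trimethylsilyl)prop-2-yn-1-ol | O[C@H](C#C[Si](C)(C)C)c1cc(OCc2ccccc2)cc(OCc2ccccc2)c1 | intermediate
26 | (1S)-1-[3,5-bis(benzyloxy)phenyl]-3-(trimethylsilyl)prop-2-yn-1-yl methanesulfonate | CS(=O)(=O)O[C@H](C#C[Si](C)(C)C)c1cc(OCc2ccccc2)cc(OCc2ccccc2)c1 | intermediate
27 | (aR)-{3-[3,5-bis(benzyloxy)phenyl]-1-(trimethylsilyl)propa-1,2-dien-1-yl}(iodo)indium methanesulfonate | CS(=O)(=O)O[In](I)C([Si](C)(C)C)=[C@]=C([H])c1cc(OCc2ccccc2)cc(OCc2ccccc2)c1 | intermediate (not isolated)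
28 | (1R,2R)-1-[4-(benzyloxy)phenyl]-2-[3,5-bis(benzyloxy)phenyl]-4-(trimethylsilyl)but-3-yn-1-ol | O[C@@H](c1ccc(OCc2ccccc2)cc1)[C@@H](C#C[Si](C)(C)C)c1cc(OCc2ccccc2)cc(OCc2ccccc2)c1 | intermediate
29 | dicyclohexylborinate of 28 carrying a (Z)-1-(dicyclohexylboryl)-1-(trimethylsilyl)alkene in place of the alkyne (boron and silicon on the same carbon, H cis to boron) | C1CCCCC1B(C1CCCCC1)O[C@@H](c1ccc(OCc2ccccc2)cc1)[C@@H](/C=C(\[Si](C)(C)C)B(C1CCCCC1)C1CCCCC1)c1cc(OCc2ccccc2)cc(OCc2ccccc2)c1 | intermediate (not isolated)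
30 | (3S,4R)-4-[4-(benzyloxy)phenyl]-3-[3,5-bis(benzyloxy)phenyl]-4-hydroxybutanoic acid | OC(=O)C[C@@H](c1cc(OCc2ccccc2)cc(OCc2ccccc2)c1)[C@@H](O)c1ccc(OCc2ccccc2)cc1 | intermediate (not isolated)
31 | (4S,5R)-5-[4-(benzyloxy)phenyl]-4-[3,5-bis(benzyloxy)phenyl]oxolan-2-one | O=C1C[C@@H](c2cc(OCc3ccccc3)cc(OCc3ccccc3)c2)[C@H](c2ccc(OCc3ccccc3)cc2)O1 | intermediate
32 | chlorozinc enolate of 31, {[(4S,5R)-5-[4-(benzyloxy)phenyl]-4-[3,5-bis(benzyloxy)phenyl]-4,5-dihydrofuran-2-yl]oxy}(chloro)zinc | Cl[Zn]OC1=C[C@@H](c2cc(OCc3ccccc3)cc(OCc3ccccc3)c2)[C@H](c2ccc(OCc3ccccc3)cc2)O1 | intermediate (not isolated)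
33 | (3S,4S,5R)-3-{(2S,3S)-6-(benzyloxy)-2-[4-(benzyloxy)phenyl]-3-[3,5-bis(benzyloxy)phenyl]-2,3-dihydro-1-benzofuran-4-yl}-5-[4-(benzyloxy)phenyl]-4-[3,5-bis(benzyloxy)phenyl]oxolan-2-one (3,4-trans) | C(Oc1ccc([C@H]2Oc3cc(OCc4ccccc4)cc([C@@H]4[C@@H](c5cc(OCc6ccccc6)cc(OCc6ccccc6)c5)[C@H](c5ccc(OCc6ccccc6)cc5)OC4=O)c3[C@@H]2c2cc(OCc3ccccc3)cc(OCc3ccccc3)c2)cc1)c1ccccc1 | intermediate
34 | lithium enolate of 33, lithium (4R,5R)-3-(benzofuran-4-yl)-4,5-diaryl-4,5-dihydrofuran-2-olate | C(Oc1ccc([C@H]2Oc3cc(OCc4ccccc4)cc(C4=C(O[Li])O[C@@H](c5ccc(OCc6ccccc6)cc5)[C@@H]4c4cc(OCc5ccccc5)cc(OCc5ccccc5)c4)c3[C@@H]2c2cc(OCc3ccccc3)cc(OCc3ccccc3)c2)cc1)c1ccccc1 | intermediate (not isolated)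
35 | (3R,4S,5R)-3-{(2S,3S)-6-(benzyloxy)-2-[4-(benzyloxy)phenyl]-3-[3,5-bis(benzyloxy)phenyl]-2,3-dihydro-1-benzofuran-4-yl}-5-[4-(benzyloxy)phenyl]-4-[3,5-bis(benzyloxy)phenyl]oxolan-2-one (3,4-cis) | C(Oc1ccc([C@H]2Oc3cc(OCc4ccccc4)cc([C@H]4[C@@H](c5cc(OCc6ccccc6)cc(OCc6ccccc6)c5)[C@H](c5ccc(OCc6ccccc6)cc5)OC4=O)c3[C@@H]2c2cc(OCc3ccccc3)cc(OCc3ccccc3)c2)cc1)c1ccccc1 | intermediate
36 | 1-(benzyloxy)-4-bromobenzene | Brc1ccc(OCc2ccccc2)cc1 | starting material
37 | [4-(benzyloxy)phenyl]lithium | [Li]c1ccc(OCc2ccccc2)cc1 | intermediate (not isolated)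
38 | [4-(benzyloxy)phenyl]cerium dichloride | Cl[Ce](Cl)c1ccc(OCc2ccccc2)cc1 | intermediate (not isolated)
39 | (3R,4S,5R)-3-{(2S,3S)-6-(benzyloxy)-2-[4-(benzyloxy)phenyl]-3-[3,5-bis(benzyloxy)phenyl]-2,3-dihydro-1-benzofuran-4-yl}-2,5-bis[4-(benzyloxy)phenyl]-4-[3,5-bis(benzyloxy)phenyl]oxolan-2-ol (both C2 anomers) | C(Oc1ccc([C@H]2Oc3cc(OCc4ccccc4)cc([C@H]4[C@@H](c5cc(OCc6ccccc6)cc(OCc6ccccc6)c5)[C@H](c5ccc(OCc6ccccc6)cc5)OC4(O)c4ccc(OCc5ccccc5)cc4)c3[C@@H]2c2cc(OCc3ccccc3)cc(OCc3ccccc3)c2)cc1)c1ccccc1 | intermediate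
40 | (2S,3S)-6-(benzyloxy)-2-[4-(benzyloxy)phenyl]-3-[3,5-bis(benzyloxy)phenyl]-4-{(2R,3R,4S,5R)-2,5-bis[4-(benzyloxy)phenyl]-4-[3,5-bis(benzyloxy)phenyl]oxolan-3-yl}-2,3-dihydro-1-benzofuran | C(Oc1ccc([C@H]2Oc3cc(OCc4ccccc4)cc([C@H]4[C@@H](c5cc(OCc6ccccc6)cc(OCc6ccccc6)c5)[C@H](c5ccc(OCc6ccccc6)cc5)O[C@H]4c4ccc(OCc5ccccc5)cc4)c3[C@@H]2c2cc(OCc3ccccc3)cc(OCc3ccccc3)c2)cc1)c1ccccc1 | intermediate
41 | (2S,3S)-4-[(2R,3R,4S,5R)-4-(3,5-dihydroxyphenyl)-2,5-bis(4-hydroxyphenyl)oxolan-3-yl]-3-(3,5-dihydroxyphenyl)-2-(4-hydroxyphenyl)-2,3-dihydro-1-benzofuran-6-ol (CNP0202577.4) | Oc1ccc([C@H]2Oc3cc(O)cc([C@H]4[C@@H](c5cc(O)cc(O)c5)[C@H](c5ccc(O)cc5)O[C@H]4c4ccc(O)cc4)c3[C@@H]2c2cc(O)cc(O)c2)cc1 | target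

**Step count**

Total: 18 steps. Longest linear sequence: 13 steps (1–5, 7–9, 14–18).

**Steps most likely to fail, with fallbacks**

1. Step 7 (proposed new method). Possible failures:
   - rhodium-mediated self-cyclotrimerisation or hydration of the alkoxyalkyne outrunning the cross-reaction;
   - thermal or metal-induced fragmentation of the secondary ynol ether;
   - insertion in the reverse orientation, placing the benzyloxy group at C5.

   Fallback (known chemistry): an ortho-quinone methide (4+1) annulation with a sulfur ylide. It carries over no numbered intermediate and replaces steps 1–8. It starts from commercial 2,4,6-trihydroxybenzaldehyde, 1-bromo-3,5-bis(benzyloxy)benzene and 4-(benzyloxy)benzyl bromide, and rejoins the route at 21.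
   - The non-chelated 4-hydroxyl is benzylated (BnBr, NaHCO3, DMF) to 4-(benzyloxy)-2,6-dihydroxybenzaldehyde F1.
   - Both remaining phenols are protected (MOMCl, i-Pr2NEt) to give 4-(benzyloxy)-2,6-bis(methoxymethoxy)benzaldehyde F2.
   - Addition of 3,5-bis(benzyloxy)phenylmagnesium bromide gives the diarylmethanol F3.
   - Aqueous HCl in methanol with sodium 4-methylbenzenesulfinate removes the acetals and traps the benzylic cation as the sulfone-resorcinol F4.
   - 4-(Benzyloxy)benzyl bromide and dimethyl sulfide give the sulfonium bromide F5.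
   - Cs2CO3 in CH2Cl2 turns F4 into the ortho-quinone methide and F5 into its ylide; conjugate addition and displacement of dimethyl sulfide by the phenoxide should give the racemic trans-dihydrobenzofuranol F6. The resorcinol is symmetric, so either hydroxyl gives the same product.
   - Preparative chromatography on a chiral stationary phase separates 21 from its (2R,3R)-enantiomer F7.

2. Step 14. Possible failures: slow oxidative addition or reductive elimination at C4, which is flanked by the C3 diarylmethine, so that triflate hydrolysis and enolate self-condensation take over.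

   Fallback: reverse the polarity of the union; it sets out from 22 and 31 and returns at 33.
   - Triflate 22 undergoes Miyaura borylation (B2pin2, PdCl2(dppf), KOAc, dioxane, 90 °C) to the pinacol boronate F8.
   - Lactone 31 is brominated through its silyl ketene acetal (LiHMDS, TMSCl, then NBS) to the α-bromolactone F9.
   - A nickel-catalysed Suzuki–Miyaura arylation of the secondary α-bromo carbonyl compound (NiCl2·glyme, 4,4′-di-tert-butyl-2,2′-bipyridine, K3PO4, dioxane, 60 °C) joins them. The alkyl radical intermediate lets the aryl group settle trans to the C4′ aryl group, which gives 33.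

3. Step 15. Possible failures: poor facial selectivity in the protonation, or epimerisation of the cis lactone back to trans during work-up or in step 16.

   Fallback: set C3′ and C2′ together by hydrogenation; it sets out from 33 and returns at 41.
   - Arylcerium reagent 38 is added to the trans lactone 33 as in step 16 to give the hemiketal F10.
   - Acid-catalysed dehydration (PPTS, toluene, 4 Å molecular sieves) gives the 2,3-diaryl-4,5-dihydrofuran F11, in which C3′ is no longer a stereocentre.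
   - Hydrogenation over Pd(OH)2/C (H2, 5 bar, EtOAc–MeOH) should add both hydrogens to the face opposite the C4′ aryl group, giving the 2′,3′-cis-3′,4′-cis oxolane, and remove the benzyl ethers in the same operation to give 41.

**Further compounds**

F1 | step 7 | 4-(benzyloxy)-2,6-dihydroxybenzaldehyde | O=Cc1c(O)cc(OCc2ccccc2)cc1O
F2 | step 7 | 4-(benzyloxy)-2,6-bis(methoxymethoxy)benzaldehyde | O=Cc1c(OCOC)cc(OCc2ccccc2)cc1OCOC
F3 | step 7 | [4-(benzyloxy)-2,6-bis(methoxymethoxy)phenyl][3,5-bis(benzyloxy)phenyl]methanol (racemic) | OC(c1cc(OCc2ccccc2)cc(OCc2ccccc2)c1)c1c(OCOC)cc(OCc2ccccc2)cc1OCOC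
F4 | step 7 | 5-(benzyloxy)-2-{[3,5-bis(benzyloxy)phenyl](4-methylbenzenesulfonyl)methyl}benzene-1,3-diol (racemic) | Cc1ccc(S(=O)(=O)C(c2cc(OCc3ccccc3)cc(OCc3ccccc3)c2)c2c(O)cc(OCc3ccccc3)cc2O)cc1
F5 | step 7 | {[4-(benzyloxy)phenyl]methyl}dimethylsulfonium bromide | C[S+](C)Cc1ccc(OCc2ccccc2)cc1.[Br-]
F6 | step 7 | racemic trans-6-(benzyloxy)-2-[4-(benzyloxy)phenyl]-3-[3,5-bis(benzyloxy)phenyl]-2,3-dihydro-1-benzofuran-4-ol (both enantiomers) | C(Oc1ccc([C@H]2Oc3cc(OCc4ccccc4)cc(O)c3[C@@H]2c2cc(OCc3ccccc3)cc(OCc3ccccc3)c2)cc1)c1ccccc1.C(Oc1ccc([C@@H]2Oc3cc(OCc4ccccc4)cc(O)c3[C@H]2c2cc(OCc3ccccc3)cc(OCc3ccccc3)c2)cc1)c1ccccc1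
F7 | step 7 | (2R,3R)-6-(benzyloxy)-2-[4-(benzyloxy)phenyl]-3-[3,5-bis(benzyloxy)phenyl]-2,3-dihydro-1-benzofuran-4-ol | C(Oc1ccc([C@@H]2Oc3cc(OCc4ccccc4)cc(O)c3[C@H]2c2cc(OCc3ccccc3)cc(OCc3ccccc3)c2)cc1)c1ccccc1
F8 | step 14 | 2-{(2S,3S)-6-(benzyloxy)-2-[4-(benzyloxy)phenyl]-3-[3,5-bis(benzyloxy)phenyl]-2,3-dihydro-1-benzofuran-4-yl}-4,4,5,5-tetramethyl-1,3,2-dioxaborolane | C(Oc1ccc([C@H]2Oc3cc(OCc4ccccc4)cc(B4OC(C)(C)C(C)(C)O4)c3[C@@H]2c2cc(OCc3ccccc3)cc(OCc3ccccc3)c2)cc1)c1ccccc1
F9 | step 14 | (4S,5R)-5-[4-(benzyloxy)phenyl]-4-[3,5-bis(benzyloxy)phenyl]-3-bromooxolan-2-one (C3 epimers) | O=C1C(Br)[C@@H](c2cc(OCc3ccccc3)cc(OCc3ccccc3)c2)[C@H](c2ccc(OCc3ccccc3)cc2)O1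
F10 | step 15 | (3S,4S,5R)-3-{(2S,3S)-6-(benzyloxy)-2-[4-(benzyloxy)phenyl]-3-[3,5-bis(benzyloxy)phenyl]-2,3-dihydro-1-benzofuran-4-yl}-2,5-bis[4-(benzyloxy)phenyl]-4-[3,5-bis(benzyloxy)phenyl]oxolan-2-ol (both C2 anomers) | C(Oc1ccc([C@H]2Oc3cc(OCc4ccccc4)cc([C@@H]4[C@@H](c5cc(OCc6ccccc6)cc(OCc6ccccc6)c5)[C@H](c5ccc(OCc6ccccc6)cc5)OC4(O)c4ccc(OCc5ccccc5)cc4)c3[C@@H]2c2cc(OCc3ccccc3)cc(OCc3ccccc3)c2)cc1)c1ccccc1
F11 | step 15 | (2S,3S)-6-(benzyloxy)-2-[4-(benzyloxy)phenyl]-3-[3,5-bis(benzyloxy)phenyl]-4-{(4R,5R)-2,5-bis[4-(benzyloxy)phenyl]-4-[3,5-bis(benzyloxy)phenyl]-4,5-dihydrofuran-3-yl}-2,3-dihydro-1-benzofuran | C(Oc1ccc([C@H]2Oc3cc(OCc4ccccc4)cc(C4=C(c5ccc(OCc6ccccc6)cc5)O[C@@H](c5ccc(OCc6ccccc6)cc5)[C@@H]4c4cc(OCc5ccccc5)cc(OCc5ccccc5)c4)c3[C@@H]2c2cc(OCc3ccccc3)cc(OCc3ccccc3)c2)cc1)c1ccccc1
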